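At 30.0 h Friday's run, charged at 1 M, holds 71.7 % of target, more than the 62.7 % of Sunday's run, charged at 0.67 M, at the later 1.67 d.

| flask | starting material | remark | time |
|---|---|---|---|
| Friday's | 1 M | the very flask that is asked about, followed so far |  |
| Sunday's | 0.67 M | run made earlier |  |
| flask | 1.0 M |  | 4.0 d |

| Friday's: time / h | Friday's: target / % | Sunday's: time / d | Sunday's: target / % |
|---|---|---|---|
| 8.00 | 46.9 | 0.333 | 39.4 |
| 15.0 | 61.1 | 0.833 | 55.3 |
| 20.0 | 68.6 | 1.67 | 62.7 |
| 30.0 | 71.7 | 4.00 | 60.6 |

(standard deviation of a reading: 1 percentage point)

- the analysis behind the earlier runs scatters by 1 percentage point, standard deviation
- a reading or a percentage of target counts all its forms, free or not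
- the reaction counts as stopped when no species that holds the starting material changes by six tenths of a point or more over the second half of the time

1. which holds at 4.0 d: what has brought the reaction to rest, or that it has not come to rest (all of the starting material has reacted / it is still moving / forward and back rates have come level)
2. how much target there is at 4.0 d, in percent of the starting material charged

Two chemists read these runs differently. The first takes a one-way second-order step, whose rate constant k comes from Friday's first reading as 0.110 M⁻¹ h⁻¹. Friday's last step is still a rise of 3.1 percentage points, so she expects the flask to be still moving, at 91.4 % of target.

The second answers that Sunday's last two readings differ by 2.1 points and that the later one is the lower, so he takes Sunday's run to have stopped. He carries one quantity from it. Averaging those readings gives 0.257 M for the remainder r, the concentration of the charge that is not target. If r stays the same at a larger charge, this flask reaches 74.3 %.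

The forecast takes the second side with a different reckoning, reading “a plateau well short of full conversion” and extending Friday's rise: forward and back rates have come level, with 72.8 % of target.

In the flask, forward and back rates have come level at 4.0 d, with 73.5 % of target, 67.7 % of the charge as crystals, and r at 0.265 M.

    target ⇌ isomer of the product A (K = 0.160, k = 0.460 h⁻¹)
    isomer of the product A ⇌ isomer of the product B (K = 0.340, k = 0.0770 h⁻¹)
    isomer of the product B ⇌ starting material (k = 0.190 h⁻¹)
    crystals ⇌ target, rate k4*(cs4 - [target]) while solid is left; crystals form when [target] > cs4 (solubility = 0.0580 M, k = 13.0 h⁻¹)
    starting material ⇌ target (K = 0.230, k = 0.130 h⁻¹)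

The first chemist keeps the early flask, which was still rising: at 0.896 d its target stood 5 points from its value at 4.0 d. Later, the relaxation half-life of starting material and dissolved target, 0.997 h, is short against 4.0 d. While crystals stand in this flask, dissolved target is at its solubility, 0.058 M, and dividing by 0.23, the equilibrium ratio of dissolved target to starting material, gives 0.252 M of starting material, the 25.2 % of the charge left at 4.0 d. With 2.5 M charged, r from Sunday's run reckons 89.7 % of target, and that neighbour flask gives 89.4 %.

All runs come from a simulation with made-up constants, and the scatter is random.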